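**Retrosynthetic overview**
1. Target 23 ⇐ triphenol 22 by twofold ortho-formylation; both tertiary carbinols come from methyl-metal additions to a C4 ketone and to a C7 nitrile/acetyl group.
2. Ring B (formed last) ⇐ key step: intramolecular Stetter reaction, the C7 aldehyde as an acyl anion adding to the C6 methylidene of an enone (C6–C7 bond, 1,4-dione 17).
3. Quaternary C10 ⇐ conjugate addition of a homoenolate (d3) equivalent to enone 10, anti to the C1 side chain (C9–C10 bond).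
4. Ring A (formed first) ⇐ enamine Michael addition/aldol condensation of aldehyde 5 with methyl vinyl ketone, then conjugate methylation/dehydrogenation.
5. C9' ⇐ iminium-catalysed Friedel–Crafts alkylation of phenol 1 with enal 2; the aromatic ring is bought.

Assumption: carbon labels follow the eudesmane numbering of the target (C9' = benzylic carbon, C1 = ring carbon bonded to it, C4 = ring carbinol carbon, C5/C10 = ring-fusion carbons, C7 = ring carbon bearing the hydroxypropyl group, C11 = its carbinol carbon); lactol 4 (C2 epimers) and Mannich bases 13/14 (C5 epimers) are used as mixtures because those centres are erased later.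

Step 1
Reactants: 1 3,5-bis(benzyloxy)phenol; 2 (E)-5-methylhex-2-enal
Product: 4 (4R)-5,7-bis(benzyloxy)-4-(2-methylpropyl)chroman-2-ol (lactol as C2 epimers), via hydroxy aldehyde 3 (not isolated)
Conditions: (S)-α,α-diphenylprolinol TMS ether (20 mol %), PhCO2H (20 mol %), CH2Cl2, 0 °C → rt
Reagents that add atoms: none
Why: Iminium-ion organocatalysis (asymmetric Friedel–Crafts conjugate addition followed by hemiacetalisation), in which the (S)-prolinol ether shields one face of the E-iminium of 2 so that the phenol carbon ortho to OH adds to the β-carbon from the open face and sets C9' as R, lactol closure pulling the equilibrium forward.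

Step 2
Reactants: 4 (4R)-5,7-bis(benzyloxy)-4-(2-methylpropyl)chroman-2-ol
Product: 5 (3R)-5-methyl-3-[2,4,6-tris(benzyloxy)phenyl]hexanal
Conditions: BnBr, K2CO3, DMF, rt
Reagents that add atoms: benzyl bromide, BrCc1ccccc1
Why: Williamson etherification of the ring-opened phenoxide–aldehyde tautomer frees the aldehyde and masks the phenol that would otherwise add back to the enones made later, without touching C9'.

Step 3
Reactants: 5 (3R)-5-methyl-3-[2,4,6-tris(benzyloxy)phenyl]hexanal; 6 methyl vinyl ketone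
Product: 8 (4S)-4-[(1R)-3-methyl-1-[2,4,6-tris(benzyloxy)phenyl]butyl]cyclohex-2-en-1-one, via keto aldehyde 7 (not isolated)
Conditions: (R)-α,α-diphenylprolinol methyl ether (10 mol %), ethyl 3,4-dihydroxybenzoate (20 mol %), neat, 4 °C; then LiOH (0.2 equiv), iPrOH, rt
Reagents that add atoms: none
Why: Enamine-catalysed Michael addition to the vinyl ketone followed by intramolecular aldol condensation (organocatalytic Robinson-type annulation) builds ring A, the E-enamine of the (R)-catalyst being attacked anti to its shielding group so that C1 is set as R under catalyst control and survives the mild dehydration.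

Step 4
Reactants: 8 (4S)-4-[(1R)-3-methyl-1-[2,4,6-tris(benzyloxy)phenyl]butyl]cyclohex-2-en-1-one
Product: 10 (4R)-3-methyl-4-[(1R)-3-methyl-1-[2,4,6-tris(benzyloxy)phenyl]butyl]cyclohex-2-en-1-one, via silyl enol ether 9 (not isolated)
Conditions: MeMgBr, CuBr·SMe2 (10 mol %), TMSCl, THF, −78 °C; crude; then Pd(OAc)2 (10 mol %), O2 (1 atm), DMSO, 25 °C
Reagents that add atoms: methylmagnesium bromide, C[Mg]Br
Why: Copper-catalysed conjugate methylation trapped as the regiodefined silyl enol ether, then Saegusa–Ito dehydrogenation (aerobic Larock variant), which can only remove the C10 hydrogen, returns a 3-methyl enone ready for a second β-addition while the transient C10 centre is erased and C1 is untouched.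

Step 5
Reactants: 10 (4R)-3-methyl-4-[(1R)-3-methyl-1-[2,4,6-tris(benzyloxy)phenyl]butyl]cyclohex-2-en-1-one; 11 2-(2-bromoethyl)-1,3-dioxolane
Product: 15 (3R,4R)-3-[2-(1,3-dioxolan-2-yl)ethyl]-3-methyl-2-methylidene-4-[(1R)-3-methyl-1-[2,4,6-tris(benzyloxy)phenyl]butyl]cyclohexan-1-one, via magnesium enolate 12 (not isolated), via Mannich base 13 (not isolated), via ammonium iodide 14 (not isolated)
Conditions: 11, Mg, THF, 25 °C; add to 10, CuBr·SMe2 (20 mol %), THF, −40 → 0 °C; Eschenmoser's salt, 0 °C → rt; crude; MeI, MeOH; NaHCO3 (aq), CH2Cl2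
Reagents that add atoms: Eschenmoser's salt (N,N-dimethylmethylideneammonium iodide), C[N+](C)=C.[I-]
Why: Copper-catalysed conjugate addition of a homoenolate (d3) equivalent, the acetal Grignard adding to C10 anti to the C1 side chain (held pseudo-axial by allylic strain with the C10 methyl) to fix the quaternary centre C10 as R, after which the regiodefined enolate is intercepted in a Mannich reaction and the amine is methylated and eliminated (Hofmann-type) to install the C6 methylidene.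

Step 6
Reactants: 15 (3R,4R)-3-[2-(1,3-dioxolan-2-yl)ethyl]-3-methyl-2-methylidene-4-[(1R)-3-methyl-1-[2,4,6-tris(benzyloxy)phenyl]butyl]cyclohexan-1-one
Product: 17 (4R,4aR,8aS)-4a-methyl-4-[(1R)-3-methyl-1-[2,4,6-tris(benzyloxy)phenyl]butyl]octahydronaphthalene-1,7(2H,8H)-dione (trans-fused), via enone aldehyde 16 (not isolated)
Conditions: HCl (cat.), THF/H2O, rt; crude; then 3-benzyl-5-(2-hydroxyethyl)-4-methylthiazolium chloride (20 mol %), Et3N (0.5 equiv), EtOH, 70 °C
Reagents that add atoms: water, O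
Why: Acetal hydrolysis then intramolecular Stetter reaction, in which the thiazolium-derived Breslow intermediate turns the C7 aldehyde into an acyl anion that adds 6-endo to the methylidene carbon C6 of the enone, joining two normally electrophilic carbons to close ring B as a 1,4-dione, while C5 equilibrates through its enol under Et3N to the more stable trans ring fusion (5S).

Step 7
Reactants: 17 (4R,4aR,8aS)-4a-methyl-4-[(1R)-3-methyl-1-[2,4,6-tris(benzyloxy)phenyl]butyl]octahydronaphthalene-1,7(2H,8H)-dione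
Product: 18 (2S,4aR,5R,8aS)-4a-methyl-5-[(1R)-3-methyl-1-[2,4,6-tris(benzyloxy)phenyl]butyl]-8-oxodecahydronaphthalene-2-carbonitrile
Conditions: TosMIC, tBuOK, DME/EtOH, 0 → 40 °C
Reagents that add atoms: TosMIC (p-toluenesulfonylmethyl isocyanide), [C-]#[N+]CS(=O)(=O)c1ccc(C)cc1
Why: Van Leusen reductive cyanation converts the unhindered ring-B ketone into the homologous nitrile (the C4 ketone is shielded by the ring fusion and the syn-axial C10 methyl), and tBuOK equilibrates C7 to the equatorial epimer (7S).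

Step 8
Reactants: 18 (2S,4aR,5R,8aS)-4a-methyl-5-[(1R)-3-methyl-1-[2,4,6-tris(benzyloxy)phenyl]butyl]-8-oxodecahydronaphthalene-2-carbonitrile
Product: 20 1-[(2S,4aR,5R,8R,8aS)-8-hydroxy-4a,8-dimethyl-5-[(1R)-3-methyl-1-[2,4,6-tris(benzyloxy)phenyl]butyl]decahydronaphthalen-2-yl]ethan-1-one, via ketimine 19 (not isolated)
Conditions: MeLi (4 equiv), Et2O/THF, −78 → 0 °C; then 1 M HCl, 0 °C, 30 min
Reagents that add atoms: methyllithium, [Li]C; water, O
Why: Organolithium 1,2-additions, MeLi attacking the C4 ketone from the equatorial side away from the syn-axial C10 methyl to give the axial tertiary alcohol (4R) and adding once to the nitrile to give an N-lithio ketimine that is hydrolysed to the methyl ketone, C7 staying equatorial.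

Step 9
Reactants: 20 1-[(2S,4aR,5R,8R,8aS)-8-hydroxy-4a,8-dimethyl-5-[(1R)-3-methyl-1-[2,4,6-tris(benzyloxy)phenyl]butyl]decahydronaphthalen-2-yl]ethan-1-one
Product: 21 (1R,4R,4aR,7S,8aS)-7-(2-hydroxypropan-2-yl)-1,4a-dimethyl-4-[(1R)-3-methyl-1-[2,4,6-tris(benzyloxy)phenyl]butyl]decahydronaphthalen-1-ol
Conditions: MeMgBr (3 equiv), THF, 0 °C → rt; NH4Cl (aq)
Reagents that add atoms: methylmagnesium bromide, C[Mg]Br
Why: Grignard addition to the methyl ketone gives the C11 tertiary alcohol without creating a stereocentre, the C4 alkoxide formed first being inert.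

Step 10
Reactants: 21 (1R,4R,4aR,7S,8aS)-7-(2-hydroxypropan-2-yl)-1,4a-dimethyl-4-[(1R)-3-methyl-1-[2,4,6-tris(benzyloxy)phenyl]butyl]decahydronaphthalen-1-ol
Product: 22 (1R,4R,4aR,7S,8aS)-7-(2-hydroxypropan-2-yl)-1,4a-dimethyl-4-[(1R)-3-methyl-1-(2,4,6-trihydroxyphenyl)butyl]decahydronaphthalen-1-ol
Conditions: H2 (1 atm), 10 % Pd/C, EtOAc/MeOH, rt
Reagents that add atoms: none
Why: Catalytic hydrogenolysis removes the three O-benzyl groups, the only reducible functions left, and leaves the tertiary alcohols and all stereocentres unchanged.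

Step 11
Reactants: 22 (1R,4R,4aR,7S,8aS)-7-(2-hydroxypropan-2-yl)-1,4a-dimethyl-4-[(1R)-3-methyl-1-(2,4,6-trihydroxyphenyl)butyl]decahydronaphthalen-1-ol
Product: 23 2,4,6-trihydroxy-5-[(1R)-1-[(1R,4R,4aS,6S,8aR)-4-hydroxy-6-(2-hydroxypropan-2-yl)-4,8a-dimethyldecahydronaphthalen-1-yl]-3-methylbutyl]benzene-1,3-dicarbaldehyde (CNP0409870.6)
Conditions: MgCl2, Et3N, (CH2O)n (excess), THF, reflux; then 1 M HCl (aq), 0 °C
Reagents that add atoms: paraformaldehyde (as formaldehyde), C=O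
Why: Casnati–Skattebøl ortho-formylation (magnesium phenoxide-directed hydroxymethylation followed by Oppenauer-type hydride transfer to formaldehyde) occurs at both free ring positions, each flanked by two phenols, under non-acidic conditions that spare the two tertiary alcohols and every stereocentre.

**Compound list**
1 | 3,5-bis(benzyloxy)phenol | Oc1cc(OCc2ccccc2)cc(OCc2ccccc2)c1 | starting material
2 | (E)-5-methylhex-2-enal | CC(C)C/C=C/C=O | starting material
3 | (3R)-3-[2,4-bis(benzyloxy)-6-hydroxyphenyl]-5-methylhexanal (open form of 4) | CC(C)C[C@@H](c1c(O)cc(OCc2ccccc2)cc1OCc1ccccc1)CC=O | intermediate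
4 | (4R)-5,7-bis(benzyloxy)-4-(2-methylpropyl)chroman-2-ol (C2 epimers) | CC(C)C[C@@H]1CC(O)Oc2cc(OCc3ccccc3)cc(OCc3ccccc3)c12 | intermediate
5 | (3R)-5-methyl-3-[2,4,6-tris(benzyloxy)phenyl]hexanal | CC(C)C[C@@H](c1c(OCc2ccccc2)cc(OCc2ccccc2)cc1OCc1ccccc1)CC=O | intermediate
6 | methyl vinyl ketone (but-3-en-2-one) | CC(=O)C=C | starting material
7 | (2R)-2-[(1R)-3-methyl-1-[2,4,6-tris(benzyloxy)phenyl]butyl]-5-oxohexanal | CC(C)C[C@@H](c1c(OCc2ccccc2)cc(OCc2ccccc2)cc1OCc1ccccc1)[C@H](C=O)CCC(C)=O | intermediate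
8 | (4S)-4-[(1R)-3-methyl-1-[2,4,6-tris(benzyloxy)phenyl]butyl]cyclohex-2-en-1-one | CC(C)C[C@@H](c1c(OCc2ccccc2)cc(OCc2ccccc2)cc1OCc1ccccc1)[C@H]1CCC(=O)C=C1 | intermediate
9 | trimethyl[[(3R,4S)-3-methyl-4-[(1R)-3-methyl-1-[2,4,6-tris(benzyloxy)phenyl]butyl]cyclohex-1-en-1-yl]oxy]silane (3,4-trans) | CC(C)C[C@@H](c1c(OCc2ccccc2)cc(OCc2ccccc2)cc1OCc1ccccc1)[C@H]1CCC(O[Si](C)(C)C)=C[C@@H]1C | intermediate
10 | (4R)-3-methyl-4-[(1R)-3-methyl-1-[2,4,6-tris(benzyloxy)phenyl]butyl]cyclohex-2-en-1-one | CC(C)C[C@@H](c1c(OCc2ccccc2)cc(OCc2ccccc2)cc1OCc1ccccc1)[C@H]1CCC(=O)C=C1C | intermediate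
11 | 2-(2-bromoethyl)-1,3-dioxolane | BrCCC1OCCO1 | starting material
12 | bromomagnesium enolate of (4R)-3-[2-(1,3-dioxolan-2-yl)ethyl]-3-methyl-4-[(1R)-3-methyl-1-[2,4,6-tris(benzyloxy)phenyl]butyl]cyclohexan-1-one | CC(C)C[C@@H](c1c(OCc2ccccc2)cc(OCc2ccccc2)cc1OCc1ccccc1)[C@H]1CCC(O[Mg]Br)=C[C@]1(C)CCC1OCCO1 | intermediate
13 | (3R,4R)-2-[(dimethylamino)methyl]-3-[2-(1,3-dioxolan-2-yl)ethyl]-3-methyl-4-[(1R)-3-methyl-1-[2,4,6-tris(benzyloxy)phenyl]butyl]cyclohexan-1-one (C2 epimers) | CC(C)C[C@@H](c1c(OCc2ccccc2)cc(OCc2ccccc2)cc1OCc1ccccc1)[C@H]1CCC(=O)C(CN(C)C)[C@]1(C)CCC1OCCO1 | intermediate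
14 | N,N,N-trimethylammonium iodide of 13 | CC(C)C[C@@H](c1c(OCc2ccccc2)cc(OCc2ccccc2)cc1OCc1ccccc1)[C@H]1CCC(=O)C(C[N+](C)(C)C)[C@]1(C)CCC1OCCO1.[I-] | intermediate
15 | (3R,4R)-3-[2-(1,3-dioxolan-2-yl)ethyl]-3-methyl-2-methylidene-4-[(1R)-3-methyl-1-[2,4,6-tris(benzyloxy)phenyl]butyl]cyclohexan-1-one | CC(C)C[C@@H](c1c(OCc2ccccc2)cc(OCc2ccccc2)cc1OCc1ccccc1)[C@H]1CCC(=O)C(=C)[C@]1(C)CCC1OCCO1 | intermediate
16 | 3-[(1R,6R)-1-methyl-2-methylidene-6-[(1R)-3-methyl-1-[2,4,6-tris(benzyloxy)phenyl]butyl]-3-oxocyclohexyl]propanal | CC(C)C[C@@H](c1c(OCc2ccccc2)cc(OCc2ccccc2)cc1OCc1ccccc1)[C@H]1CCC(=O)C(=C)[C@]1(C)CCC=O | intermediate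
17 | (4R,4aR,8aS)-4a-methyl-4-[(1R)-3-methyl-1-[2,4,6-tris(benzyloxy)phenyl]butyl]octahydronaphthalene-1,7(2H,8H)-dione | CC(C)C[C@@H](c1c(OCc2ccccc2)cc(OCc2ccccc2)cc1OCc1ccccc1)[C@H]1CCC(=O)[C@H]2CC(=O)CC[C@]12C | intermediate
18 | (2S,4aR,5R,8aS)-4a-methyl-5-[(1R)-3-methyl-1-[2,4,6-tris(benzyloxy)phenyl]butyl]-8-oxodecahydronaphthalene-2-carbonitrile | CC(C)C[C@@H](c1c(OCc2ccccc2)cc(OCc2ccccc2)cc1OCc1ccccc1)[C@H]1CCC(=O)[C@H]2C[C@@H](C#N)CC[C@]12C | intermediate
19 | ketimine of 20 (C7 ethanimine, C4 tertiary alcohol) | CC(C)C[C@@H](c1c(OCc2ccccc2)cc(OCc2ccccc2)cc1OCc1ccccc1)[C@H]1CC[C@@](C)(O)[C@H]2C[C@@H](C(C)=N)CC[C@]12C | intermediate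
20 | 1-[(2S,4aR,5R,8R,8aS)-8-hydroxy-4a,8-dimethyl-5-[(1R)-3-methyl-1-[2,4,6-tris(benzyloxy)phenyl]butyl]decahydronaphthalen-2-yl]ethan-1-one | CC(C)C[C@@H](c1c(OCc2ccccc2)cc(OCc2ccccc2)cc1OCc1ccccc1)[C@H]1CC[C@@](C)(O)[C@H]2C[C@@H](C(C)=O)CC[C@]12C | intermediate
21 | (1R,4R,4aR,7S,8aS)-7-(2-hydroxypropan-2-yl)-1,4a-dimethyl-4-[(1R)-3-methyl-1-[2,4,6-tris(benzyloxy)phenyl]butyl]decahydronaphthalen-1-ol | CC(C)C[C@@H](c1c(OCc2ccccc2)cc(OCc2ccccc2)cc1OCc1ccccc1)[C@H]1CC[C@@](C)(O)[C@H]2C[C@@H](C(C)(C)O)CC[C@]12C | intermediate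
22 | (1R,4R,4aR,7S,8aS)-7-(2-hydroxypropan-2-yl)-1,4a-dimethyl-4-[(1R)-3-methyl-1-(2,4,6-trihydroxyphenyl)butyl]decahydronaphthalen-1-ol | CC(C)C[C@@H](c1c(O)cc(O)cc1O)[C@H]1CC[C@@](C)(O)[C@H]2C[C@@H](C(C)(C)O)CC[C@]12C | intermediate
23 | 2,4,6-trihydroxy-5-[(1R)-1-[(1R,4R,4aS,6S,8aR)-4-hydroxy-6-(2-hydroxypropan-2-yl)-4,8a-dimethyldecahydronaphthalen-1-yl]-3-methylbutyl]benzene-1,3-dicarbaldehyde | CC(C)C[C@@H](c1c(O)c(C=O)c(O)c(C=O)c1O)[C@H]1CC[C@@](C)(O)[C@H]2C[C@@H](C(C)(C)O)CC[C@]12C | target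

**Totals and risks**
Total step count: 11. Longest linear sequence: 11 (1 + 2 → 23).

The three steps most likely to fail are 5, 6 and 11.

Step 5 must add a functionalised Grignard reagent to a β,β-disubstituted enone next to a very bulky C1 substituent and then trap the hindered enolate. The fallback sets out from 10 and comes back at 16. Hosomi–Sakurai allylation (allyltrimethylsilane, TiCl4, CH2Cl2, −78 °C) forms the quaternary centre by a Lewis-acid pathway that tolerates hindered enones, again anti to the C1 side chain. The titanium enolate is trapped with Eschenmoser's salt to give the allyl Mannich base F1. MeI then NaHCO3 gives the allyl methylidene ketone F2. Aldehyde-selective (anti-Markovnikov) Wacker oxidation of the terminal alkene (PdCl2(PhCN)2, CuCl2, AgNO2, O2, tBuOH/MeNO2) gives 16, which enters the carbene stage of Step 6.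

Step 6 may suffer from intermolecular benzoin or enone oligomerisation instead of the 6-endo acyl-anion closure. The fallback sets out from 16 (made from 15 by the same acetal hydrolysis) and comes back at 17. SmI2 (2.5 equiv, THF/MeOH, −78 °C) effects a reductive ketyl–enone cyclisation, which still unites the two electrophilic carbons C7 and C6, and gives the hydroxy ketone F3 as C7 epimers. Dess–Martin periodinane then oxidises it to 17, with C5 equilibrated by Et3N.

Step 11 may stop at the mono-aldehyde. The fallback sets out from 22 and comes back at 23. Twofold Lederer–Manasse hydroxymethylation (37 % aq. CH2O, KOH, MeOH/H2O, 0 °C) gives the bis(hydroxymethyl) triphenol F4. It is oxidised at once at the two benzylic alcohols only (activated MnO2, acetone, 25 °C) to 23.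

**Further compounds**
F1 | step 5 | (3R,4R)-2-[(dimethylamino)methyl]-3-methyl-4-[(1R)-3-methyl-1-[2,4,6-tris(benzyloxy)phenyl]butyl]-3-(prop-2-en-1-yl)cyclohexan-1-one (C2 epimers) | CC(C)C[C@@H](c1c(OCc2ccccc2)cc(OCc2ccccc2)cc1OCc1ccccc1)[C@H]1CCC(=O)C(CN(C)C)[C@]1(C)CC=C
F2 | step 5 | (3R,4R)-3-methyl-2-methylidene-4-[(1R)-3-methyl-1-[2,4,6-tris(benzyloxy)phenyl]butyl]-3-(prop-2-en-1-yl)cyclohexan-1-one | CC(C)C[C@@H](c1c(OCc2ccccc2)cc(OCc2ccccc2)cc1OCc1ccccc1)[C@H]1CCC(=O)C(=C)[C@]1(C)CC=C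
F3 | step 6 | (4R,4aR,8aS)-7-hydroxy-4a-methyl-4-[(1R)-3-methyl-1-[2,4,6-tris(benzyloxy)phenyl]butyl]octahydronaphthalen-1(2H)-one (C7 epimers) | CC(C)C[C@@H](c1c(OCc2ccccc2)cc(OCc2ccccc2)cc1OCc1ccccc1)[C@H]1CCC(=O)[C@H]2CC(O)CC[C@]12C
F4 | step 11 | (1R,4R,4aR,7S,8aS)-4-[(1R)-1-[2,4,6-trihydroxy-3,5-bis(hydroxymethyl)phenyl]-3-methylbutyl]-7-(2-hydroxypropan-2-yl)-1,4a-dimethyldecahydronaphthalen-1-ol | CC(C)C[C@@H](c1c(O)c(CO)c(O)c(CO)c1O)[C@H]1CC[C@@](C)(O)[C@H]2C[C@@H](C(C)(C)O)CC[C@]12C
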